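The C4 ketone of flavanone ring C lies two carbons from the benzylic C2–H stereocentre, and C2 hangs on O1, which sits on ring A ortho to C4a. Cutting C3–C4 and C2–H together turns ring C into a ring A aldehyde (C4) plus a 1-aryl vinyl ether on O1 (C2=C3), an isomer of the product.
The O1–C2(=C3H2) enol ether comes from Petasis methylenation of the aryl ester between the ring B acid and the ring A phenol. The aldehyde is masked as a dioxolane, and the step is run before the flavone carbonyl is present.
The ring B C2′–flavone C8 biaryl bond comes from Suzuki coupling of a ring B pinacol boronate with 8-iodo-tetra-O-benzylluteolin.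
The four benzene rings and the flavone pyranone are bought. Flavanone ring C is the only ring built, in the penultimate step, and eightfold hydrogenolysis follows.
Key step: step 13

Assumption: the SMILES defines only C2. The tetra-ortho-substituted axis between ring B C2′ and flavone C8 is left open, so it is not controlled, and both axial forms of the (2S) series are taken as the target.

Step 1
Reactants: 1 2-bromo-3-hydroxy-4-methoxybenzaldehyde
Product: 2 2-bromo-3,4-dihydroxybenzaldehyde
Conditions: BBr3 (2.5 equiv), CH2Cl2, −78 °C → rt; then H2O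
Reagents that add atoms: none
Why: Lewis acid ether cleavage, in which BBr3 binds the free C3 hydroxyl and the neighbouring methoxy oxygen and bromide removes the methyl group by SN2 attack, while the aryl bromide and the aldehyde are left alone at low temperature.

Step 2
Reactants: 2 2-bromo-3,4-dihydroxybenzaldehyde
Product: 3 3,4-bis(benzyloxy)-2-bromobenzaldehyde
Conditions: BnBr (2.4 equiv), K2CO3, DMF, 60 °C
Reagents that add atoms: benzyl bromide, BrCc1ccccc1
Why: Williamson ether synthesis on both acidic catechol hydroxyls, with the non-enolisable aldehyde and the aryl bromide inert to K2CO3.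

Step 3
Reactants: 3 3,4-bis(benzyloxy)-2-bromobenzaldehyde
Product: 4 3,4-bis(benzyloxy)-2-bromobenzoic acid
Conditions: NaClO2, NaH2PO4, 2-methyl-2-butene, t-BuOH/THF/H2O, rt
Reagents that add atoms: sodium chlorite, [Na+].[O-]Cl=O
Why: Pinnick oxidation takes the aryl aldehyde to the acid under buffered conditions, and the alkene traps hypochlorous acid before it can chlorinate the electron-rich ring.

Step 4
Reactants: 5 2,4,6-trihydroxybenzaldehyde
Product: 6 2,4-bis(benzyloxy)-6-hydroxybenzaldehyde
Conditions: BnBr (2.05 equiv), K2CO3 (2.1 equiv), DMF, 0 °C → rt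
Reagents that add atoms: benzyl bromide, BrCc1ccccc1
Why: Williamson ether synthesis should stop after two alkylations, because the last ortho hydroxyl is held in a hydrogen bond to the formyl oxygen and is the least nucleophilic.

Step 5
Reactants: 4 3,4-bis(benzyloxy)-2-bromobenzoic acid; 6 2,4-bis(benzyloxy)-6-hydroxybenzaldehyde
Product: 7 3,5-bis(benzyloxy)-2-formylphenyl 3,4-bis(benzyloxy)-2-bromobenzoate
Conditions: DCC, DMAP (cat.), CH2Cl2, 0 °C → rt
Reagents that add atoms: none
Why: Steglich esterification, in which DMAP relays the acyl group to the chelated phenol, is the same O-aroylation that routinely opens Baker–Venkataraman sequences on 2-hydroxyaryl carbonyl compounds.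

Step 6
Reactants: 7 3,5-bis(benzyloxy)-2-formylphenyl 3,4-bis(benzyloxy)-2-bromobenzoate
Product: 8 3,5-bis(benzyloxy)-2-(1,3-dioxolan-2-yl)phenyl 3,4-bis(benzyloxy)-2-bromobenzoate
Conditions: TMSOCH2CH2OTMS, TMSOTf (5 mol %), CH2Cl2, −78 → −20 °C; pyridine quench
Reagents that add atoms: 1,2-bis(trimethylsiloxy)ethane, C[Si](C)(C)OCCO[Si](C)(C)C
Why: Noyori acetalisation is aprotic and driven by formation of the disiloxane, so even this donor-stabilised aldehyde should be converted and the aryl ester meets no free alcohol that could transesterify it.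

Step 7
Reactants: 8 3,5-bis(benzyloxy)-2-(1,3-dioxolan-2-yl)phenyl 3,4-bis(benzyloxy)-2-bromobenzoate
Product: 9 2-[2,4-bis(benzyloxy)-6-({1-[3,4-bis(benzyloxy)-2-bromophenyl]ethenyl}oxy)phenyl]-1,3-dioxolane
Conditions: Cp2TiMe2 (2.5 equiv), toluene, 75 °C, dark; filtration through basic alumina
Reagents that add atoms: dimethyltitanocene, [CH3-].[CH3-].[Ti+4].c1cc[cH-]c1.c1cc[cH-]c1
Why: Petasis methylenation (thermal release of Cp2Ti=CH2, [2+2] addition to the ester carbonyl, cycloreversion) is the classic conversion of aryl benzoates into 1-aryloxy-1-arylethenes, it tolerates acetal, aryl bromide and benzyl ethers, and it is placed here because the flavone C4 carbonyl would also be methylenated.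

Step 8
Reactants: 9 2-[2,4-bis(benzyloxy)-6-({1-[3,4-bis(benzyloxy)-2-bromophenyl]ethenyl}oxy)phenyl]-1,3-dioxolane
Product: 11 2-[2,4-bis(benzyloxy)-6-({1-[3,4-bis(benzyloxy)-2-(4,4,5,5-tetramethyl-1,3,2-dioxaborolan-2-yl)phenyl]ethenyl}oxy)phenyl]-1,3-dioxolane, via aryllithium 10 (not isolated)
Conditions: n-BuLi (1.05 equiv), THF, −78 °C; i-PrOBpin, −78 °C → rt; H2O
Reagents that add atoms: 2-isopropoxy-4,4,5,5-tetramethyl-1,3,2-dioxaborolane, CC(C)OB1OC(C)(C)C(C)(C)O1; n-butyllithium, [Li]CCCC (lithium of 10 only)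
Why: Bromine–lithium exchange at −78 °C outruns benzylic deprotonation, compound 9 holds no electrophilic group, and the aryllithium is trapped by the borate ester (lithiation–borylation).

Step 9
Reactants: 11 ring B pinacol boronate with dioxolane
Product: 12 2,4-bis(benzyloxy)-6-({1-[3,4-bis(benzyloxy)-2-(4,4,5,5-tetramethyl-1,3,2-dioxaborolan-2-yl)phenyl]ethenyl}oxy)benzaldehyde
Conditions: PPTS (10 mol %), THF/H2O (4:1), 0 °C → rt; NaHCO3 quench; Et3N-deactivated silica
Reagents that add atoms: water, O
Why: Specific-acid acetal hydrolysis, in which the dioxolane ionises to an oxocarbenium ion stabilised by the three ring A oxygens and should cleave orders of magnitude faster than the weakly basic, twisted aryl enol ether is protonated at C3, the large excess of water captures the cation before C3 can attack it, and boronate and benzyl ethers are inert to PPTS.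

Step 10
Reactants: 13 luteolin
Product: 14 5,7,3′,4′-tetra-O-benzylluteolin
Conditions: BnBr (6 equiv), K2CO3, DMF, 80 °C
Reagents that add atoms: benzyl bromide, BrCc1ccccc1
Why: Exhaustive Williamson ether synthesis, with heat and excess reagent needed only for the C5 hydroxyl that is hydrogen-bonded to the C4 carbonyl.

Step 11
Reactants: 14 5,7,3′,4′-tetra-O-benzylluteolin
Product: 15 8-iodo-5,7,3′,4′-tetra-O-benzylluteolin
Conditions: I2, AgO2CCF3 (1.05 equiv each), CH2Cl2, 0 °C → rt, dark
Reagents that add atoms: iodine, [I][I]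
Why: Electrophilic aromatic iodination goes to the benzo ring activated by three oxygens and within it to C8, as is usual for fully etherified 5,7-dioxygenated flavones, because C6 is shielded by two benzyloxy groups.

Step 12
Reactants: 12 ring B pinacol boronate aldehyde; 15 8-iodo-5,7,3′,4′-tetra-O-benzylluteolin
Product: 16 2-[(1-arylvinyl)oxy]-4,6-bis(benzyloxy)benzaldehyde, aryl = 3,4-bis(benzyloxy)-2-(5,7,3′,4′-tetra-O-benzylluteolin-8-yl)phenyl (axis racemic)
Conditions: Pd(OAc)2 (10 mol %), SPhos (20 mol %), K3PO4 (3 equiv), toluene/H2O (10:1), 90 °C, degassed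
Reagents that add atoms: none
Why: Suzuki–Miyaura coupling with a bulky, electron-rich dialkylbiarylphosphine on zerovalent palladium is the established answer to tetra-ortho-substituted biaryls, 8-iodoflavone ethers are proven electrophiles, and the basic two-phase medium leaves enol ether, aldehyde and flavone untouched.

Step 13
Reactants: 16 2-[(1-arylvinyl)oxy]-4,6-bis(benzyloxy)benzaldehyde with the hexabenzyl ring B–flavone biaryl
Product: 17 (2S)-octa-O-benzyl target (flavanone ring C closed, 2S)
Conditions: [Rh(cod)Cl]2 (5 mol %), DTBM-SEGPHOS (11 mol %, in the antipode that leads to 2S), Na[B(3,5-(CF3)2C6H3)4] (10 mol %), 2,6-di-tert-butyl-4-methylpyridine (10 mol %), 4 Å MS, 1,4-dioxane, 60 → 90 °C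
Reagents that add atoms: none
Why: Proposed new method: the cationic monovalent rhodium bisphosphine inserts into the ring A aldehyde C–H to give an acyl trivalent rhodium hydride that is held by the flanking C5 benzyloxy oxygen and the bound alkene, the hydride migrates to C2 (the oxygen- and aryl-bearing, electron-poor end of the enol ether) while rhodium takes the nucleophilic terminal C3, and C–C reductive elimination from the seven-membered acyl alkyl rhodacycle forms C3–C4. The closest known reaction type is the endo- and enantioselective rhodium hydroacylation of ortho-(2-substituted allyl)benzaldehydes to 3-substituted tetralones and of N-(1-substituted vinyl) heteroaryl aldehydes, and the step is new because an aryl 1-arylvinyl ether, with O1 in place of the benzylic CH2, has not served as the alkene. Ring C closes in the 6-endo mode with both alkene carbons inside the ring, whereas the 5-exo alternative would need a tertiary, oxygen-bearing alkyl rhodium at C2 next to the hindered ring B and would end in a 2-aryl-2-methylbenzofuran-3-one. The C2 stereocentre is set in the hydride insertion by the alkene enantioface that the twofold-symmetric ligand pocket offers to Rh–H, the ligand antipode that gives 2S is fixed beforehand on 2-[(1-phenylvinyl)oxy]benzaldehyde (its product, flavanone, has a known sign of rotation), and catalyst control has to override the racemic biaryl axis. The step needs endo over exo insertion (secured by enol ether polarity and 1,1-disubstitution), hydroacylation over decarbonylation (secured by ortho-oxygen chelation of the acyl rhodium), and insertion over β-aryloxide elimination along Rh–C3–C2–O1 (held back because O1 is an endocyclic member of the rhodacycle and cannot become syn-coplanar with Rh–C3). The sodium borate activator and the hindered pyridine keep out silver and Brønsted acid, which would drive polar attack of C3 on the aldehyde toward a flavylium salt, and the neutral medium gives the product no retro-oxa-Michael path to the chalcone, so C2 should keep its configuration.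

Step 14
Reactants: 17 (2S)-octa-O-benzyl target
Product: 18 CNP0265600.1, (2S)-eriodictyol-(2′→8″)-luteolin
Conditions: H2 (1 atm), Pd(OH)2/C, THF/MeOH (1:1), rt; filtration; Sephadex LH-20 (MeOH, 0.1 % HCO2H)
Reagents that add atoms: none
Why: Catalytic hydrogenolysis removes the eight benzyl ethers far faster than it touches the flavone pyranone double bond, the ring C ketone or the C2–O1 bond, and the base-free, slightly acidic work-up avoids ring opening through the para-quinone methide of the free C4′ phenol that would racemise C2.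

Compound list
1 | 2-bromo-3-hydroxy-4-methoxybenzaldehyde | COc1ccc(C=O)c(Br)c1O | starting material
2 | 2-bromo-3,4-dihydroxybenzaldehyde | O=Cc1ccc(O)c(O)c1Br | intermediate
3 | 3,4-bis(benzyloxy)-2-bromobenzaldehyde | O=Cc1ccc(OCc2ccccc2)c(OCc2ccccc2)c1Br | intermediate
4 | 3,4-bis(benzyloxy)-2-bromobenzoic acid | OC(=O)c1ccc(OCc2ccccc2)c(OCc2ccccc2)c1Br | intermediate
5 | 2,4,6-trihydroxybenzaldehyde | O=Cc1c(O)cc(O)cc1O | starting material
6 | 2,4-bis(benzyloxy)-6-hydroxybenzaldehyde | O=Cc1c(O)cc(OCc2ccccc2)cc1OCc1ccccc1 | intermediate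
7 | 3,5-bis(benzyloxy)-2-formylphenyl 3,4-bis(benzyloxy)-2-bromobenzoate | O=Cc1c(OC(=O)c2ccc(OCc3ccccc3)c(OCc3ccccc3)c2Br)cc(OCc2ccccc2)cc1OCc1ccccc1 | intermediate
8 | 3,5-bis(benzyloxy)-2-(1,3-dioxolan-2-yl)phenyl 3,4-bis(benzyloxy)-2-bromobenzoate | O=C(Oc1cc(OCc2ccccc2)cc(OCc2ccccc2)c1C1OCCO1)c1ccc(OCc2ccccc2)c(OCc2ccccc2)c1Br | intermediate
9 | 2-[2,4-bis(benzyloxy)-6-({1-[3,4-bis(benzyloxy)-2-bromophenyl]ethenyl}oxy)phenyl]-1,3-dioxolane | C=C(Oc1cc(OCc2ccccc2)cc(OCc2ccccc2)c1C1OCCO1)c1ccc(OCc2ccccc2)c(OCc2ccccc2)c1Br | intermediate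
10 | 2-lithio analogue of 9 (aryllithium, not isolated) | C=C(Oc1cc(OCc2ccccc2)cc(OCc2ccccc2)c1C1OCCO1)c1ccc(OCc2ccccc2)c(OCc2ccccc2)c1[Li] | intermediate
11 | ring B pinacol boronate with dioxolane | C=C(Oc1cc(OCc2ccccc2)cc(OCc2ccccc2)c1C1OCCO1)c1ccc(OCc2ccccc2)c(OCc2ccccc2)c1B1OC(C)(C)C(C)(C)O1 | intermediate
12 | 2,4-bis(benzyloxy)-6-({1-[3,4-bis(benzyloxy)-2-(pinacolboryl)phenyl]ethenyl}oxy)benzaldehyde | O=Cc1c(OC(=C)c2ccc(OCc3ccccc3)c(OCc3ccccc3)c2B2OC(C)(C)C(C)(C)O2)cc(OCc2ccccc2)cc1OCc1ccccc1 | intermediate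
13 | luteolin | O=c1cc(-c2ccc(O)c(O)c2)oc2cc(O)cc(O)c12 | starting material
14 | 5,7,3′,4′-tetra-O-benzylluteolin | O=c1cc(-c2ccc(OCc3ccccc3)c(OCc3ccccc3)c2)oc2cc(OCc3ccccc3)cc(OCc3ccccc3)c12 | intermediate
15 | 8-iodo-5,7,3′,4′-tetra-O-benzylluteolin | O=c1cc(-c2ccc(OCc3ccccc3)c(OCc3ccccc3)c2)oc2c(I)c(OCc3ccccc3)cc(OCc3ccccc3)c12 | intermediate
16 | hydroacylation precursor, 2-[(1-arylvinyl)oxy]-4,6-bis(benzyloxy)benzaldehyde with the hexabenzyl ring B–flavone biaryl | O=Cc1c(OC(=C)c2ccc(OCc9ccccc9)c(OCc9ccccc9)c2-c2c(OCc9ccccc9)cc(OCc9ccccc9)c3c(=O)cc(-c4ccc(OCc9ccccc9)c(OCc9ccccc9)c4)oc23)cc(OCc9ccccc9)cc1OCc9ccccc9 | intermediate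
17 | (2S)-octa-O-benzyl target | O=C1C[C@@H](c2ccc(OCc9ccccc9)c(OCc9ccccc9)c2-c2c(OCc9ccccc9)cc(OCc9ccccc9)c3c(=O)cc(-c4ccc(OCc9ccccc9)c(OCc9ccccc9)c4)oc23)Oc2cc(OCc9ccccc9)cc(OCc9ccccc9)c21 | intermediate
18 | CNP0265600.1, (2S)-eriodictyol-(2′→8″)-luteolin | O=C1C[C@@H](c2ccc(O)c(O)c2-c2c(O)cc(O)c3c(=O)cc(-c4ccc(O)c(O)c4)oc23)Oc2cc(O)cc(O)c21 | target

Total step count: 14. Longest linear sequence: 11 steps (1, 2, 3, 5, 6, 7, 8, 9, 12, 13, 14).

Steps most likely to fail

Step 13. The di-ortho-substituted aldehyde may lose CO, the many oxygen donors may arrest the catalyst, insertion may go exo, and facial selectivity may be poor or mismatched with one axial form. The fallback uses known chemistry. It sets out from 15 and 3 and comes back at 17.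
- Miyaura borylation of 15 (B2pin2, PdCl2(dppf), KOAc, dioxane, 90 °C) would give tetra-O-benzylluteolin-8-yl pinacol boronate F1.
- Suzuki coupling of F1 with the activated bromoaldehyde 3 (Pd(OAc)2, SPhos, K3PO4, toluene/H2O) would give biaryl aldehyde F2.
- Claisen–Schmidt condensation with commercial 2-hydroxy-4,6-bis(benzyloxy)acetophenone (CC(=O)c1c(O)cc(OCc2ccccc2)cc1OCc1ccccc1; Ba(OH)2·8H2O, MeOH/THF) would give 2′-hydroxychalcone F3.
- Oxa-Michael closure (NaOAc, EtOH/THF, reflux) would give racemic octa-O-benzyl flavanone F4.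
- Kinetic resolution by Noyori–Ikariya transfer hydrogenation (Cp*RhCl[(R,R)-TsDPEN], HCO2H/Et3N, EtOAc, rt) should reduce the 2R ketone to cis-(2R,4R)-flavan-4-ol F5 and leave 17.

Step 12. Transmetalation at the tetra-ortho-substituted junction may be slow enough for protodeboronation of the ring B boronate and reductive deiodination of the flavone to take over. The fallback sets out from 9 and comes back at 16.
- Aryllithium 10, generated from 9 as in step 8, would be transmetalated with ZnCl2 to arylzinc chloride F6.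
- Negishi coupling of F6 with 15 (Pd2(dba)3, RuPhos, THF, 60 °C) needs neither base nor water, so the proton source for loss of the metal is gone. It would give biaryl dioxolane F7.
- Unmasking F7 under the conditions of step 9 would give 16.

Step 9. The enol ether may be protonated at C3 and hydrolysed, or C3 may close onto the acetal-derived oxocarbenium ion during unmasking. The fallback dispenses with the mask and with titanium, and so also bypasses steps 3 and 5 to 8. It sets out from 3, 6 and 15 and comes back at 16.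
- Ohira–Bestmann alkynylation of 3 (dimethyl (1-diazo-2-oxopropyl)phosphonate, K2CO3, MeOH/THF) would give aryl alkyne F8.
- Gold-catalysed Markovnikov hydrophenoxylation of F8 with phenol 6 (Ph3PAuNTf2, toluene, 60 °C) would give bromo vinyl ether aldehyde F9 with the formyl group free throughout.
- Suzuki coupling of F9 with flavone boronate F1, made from 15 as above (Pd(OAc)2, SPhos, K3PO4, toluene/H2O, 90 °C), would give 16.
- The gold step is less secure with a chelated phenol and a terminal alkyne, which is why it is held in reserve.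

Further compounds
F1 | step 13 | 5,7,3′,4′-tetra-O-benzylluteolin-8-yl pinacol boronate | O=c1cc(-c2ccc(OCc3ccccc3)c(OCc3ccccc3)c2)oc2c(B3OC(C)(C)C(C)(C)O3)c(OCc3ccccc3)cc(OCc3ccccc3)c12
F2 | step 13 | 3,4-bis(benzyloxy)-2-(5,7,3′,4′-tetra-O-benzylluteolin-8-yl)benzaldehyde | O=Cc1ccc(OCc9ccccc9)c(OCc9ccccc9)c1-c1c(OCc9ccccc9)cc(OCc9ccccc9)c2c(=O)cc(-c3ccc(OCc9ccccc9)c(OCc9ccccc9)c3)oc12
F3 | step 13 | (E)-2′-hydroxy-4′,6′-bis(benzyloxy)chalcone of F2 | O=C(/C=C/c1ccc(OCc9ccccc9)c(OCc9ccccc9)c1-c1c(OCc9ccccc9)cc(OCc9ccccc9)c2c(=O)cc(-c3ccc(OCc9ccccc9)c(OCc9ccccc9)c3)oc12)c1c(O)cc(OCc9ccccc9)cc1OCc9ccccc9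
F4 | step 13 | racemic octa-O-benzyl flavanone | O=C1CC(c2ccc(OCc9ccccc9)c(OCc9ccccc9)c2-c2c(OCc9ccccc9)cc(OCc9ccccc9)c3c(=O)cc(-c4ccc(OCc9ccccc9)c(OCc9ccccc9)c4)oc23)Oc2cc(OCc9ccccc9)cc(OCc9ccccc9)c21
F5 | step 13 | cis-(2R,4R)-octa-O-benzyl flavan-4-ol | O[C@@H]1C[C@H](c2ccc(OCc9ccccc9)c(OCc9ccccc9)c2-c2c(OCc9ccccc9)cc(OCc9ccccc9)c3c(=O)cc(-c4ccc(OCc9ccccc9)c(OCc9ccccc9)c4)oc23)Oc2cc(OCc9ccccc9)cc(OCc9ccccc9)c21
F6 | step 12 | arylzinc chloride derived from 10 | C=C(Oc1cc(OCc2ccccc2)cc(OCc2ccccc2)c1C1OCCO1)c1ccc(OCc2ccccc2)c(OCc2ccccc2)c1[Zn]Cl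
F7 | step 12 | dioxolane of 16 | C=C(Oc1cc(OCc9ccccc9)cc(OCc9ccccc9)c1C1OCCO1)c1ccc(OCc9ccccc9)c(OCc9ccccc9)c1-c1c(OCc9ccccc9)cc(OCc9ccccc9)c2c(=O)cc(-c3ccc(OCc9ccccc9)c(OCc9ccccc9)c3)oc12
F8 | step 9 | 1,2-bis(benzyloxy)-3-bromo-4-ethynylbenzene | C#Cc1ccc(OCc2ccccc2)c(OCc2ccccc2)c1Br
F9 | step 9 | 2,4-bis(benzyloxy)-6-({1-[3,4-bis(benzyloxy)-2-bromophenyl]ethenyl}oxy)benzaldehyde | O=Cc1c(OC(=C)c2ccc(OCc3ccccc3)c(OCc3ccccc3)c2Br)cc(OCc2ccccc2)cc1OCc1ccccc1
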